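**Plan**

- Numbering (bicyclo[3.2.1]octane): C1 methoxy bridgehead, C2 CH–OAc, C3 C(OMe)=, C4 =CH, C5 allyl bridgehead, C6 CH–CH3, C7 CH–aryl, C8 bridging C=O.
- Retrosynthesis: remove the acetate, take C2–OH back to the ketone and saturate C3=C4. The C8 ketone then lies between both bridgeheads, and C2=O is 1,3 to it through C1 and 1,5 to it through C5–C4–C3. Ring C1–C2–C3–C4–C5–C8 is therefore a Michael–Claisen retron, and C4–C5 and C1–C2 are cut together to give a cyclopentanone enolate and methyl 2-methoxyacrylate.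
- The enolate is traced back by cutting C6–CH3 (conjugate addition), C5–allyl (Stille coupling), C1–O (enolate oxidation) and C7–aryl (conjugate addition) to (R)-4-silyloxycyclopentenone.
- Forward: the five-membered ring (C1, C5, C6, C7, C8) is bought and receives aryl, methoxy, allyl and methyl in turn. The six-membered ring is then closed in one operation, which gives the bicycle, and three oxidation-level adjustments finish the route.
- Stereochemistry: the purchased silyloxy stereocentre sets C7 (aryl anti to OSi). C7 sets C6 (methyl anti to aryl), C6 sets C5 (acrylate anti to methyl), the tether sets C1, and the endo aryl group sends hydride to the exo face of C2.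

Key step: step 8

Assumption: methyl 2-methoxyacrylate (12) and the aryl Grignard solution (2) are taken as catalogue reagents.

**Route**

Step 1
Reactants: 1 (4R)-4-[(tert-butyldimethylsilyl)oxy]cyclopent-2-en-1-one; 2 (3,4,5-trimethoxyphenyl)magnesium bromide
Product: 3 {[(3S,4R)-4-[(tert-butyldimethylsilyl)oxy]-3-(3,4,5-trimethoxyphenyl)cyclopent-1-en-1-yl]oxy}trimethylsilane
Conditions: CuBr·SMe2 (10 mol %), Me3SiCl, THF, −78 °C; Et3N, cold aq. NaHCO3 work-up
Reagents that add atoms: chlorotrimethylsilane, C[Si](C)(C)Cl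
Why: Copper-catalysed conjugate addition of the aryl Grignard reagent with in situ silyl trapping should place the aryl group anti to the neighbouring silyloxy group, as is general for 4-silyloxycyclopentenones, so the purchased stereocentre sets the benzylic centre (later C7) and the enolate is stored as one regioisomer.

Step 2
Reactants: 3
Product: 5 (2R,3R,4R)-4-[(tert-butyldimethylsilyl)oxy]-2-hydroxy-3-(3,4,5-trimethoxyphenyl)cyclopentan-1-one, via silyloxy ketone 4 (not isolated)
Conditions: mCPBA, NaHCO3, CH2Cl2, −20 °C; then 1 M HCl, THF, 0 °C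
Reagents that add atoms: 3-chloroperoxybenzoic acid, OOC(=O)c1cccc(Cl)c1
Why: Rubottom oxidation, in which the enol ether is epoxidised on the face anti to the adjacent aryl group, the silyl group migrates to give 4 and mild acid removes only the trimethylsilyl group, should give the α-hydroxy ketone with OH trans to aryl.

Step 3
Reactants: 5
Product: 6 (2R,3R,4R)-4-[(tert-butyldimethylsilyl)oxy]-2-methoxy-3-(3,4,5-trimethoxyphenyl)cyclopentan-1-one
Conditions: MeI, Ag2O, 4 Å MS, MeCN, rt, dark
Reagents that add atoms: iodomethane, CI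
Why: Silver oxide-mediated O-methylation (Purdie conditions) is mild enough to leave the β-silyloxy ketone and the α-stereocentre untouched, and no new stereocentre is formed.

Step 4
Reactants: 6
Product: 7 (4R,5R)-5-methoxy-4-(3,4,5-trimethoxyphenyl)cyclopent-2-en-1-one
Conditions: DBU, CH2Cl2, 0 °C
Reagents that add atoms: none
Why: E1cB elimination of silanolate through the enolate on the CH2 side, the standard conversion of 4-silyloxycyclopentanones into cyclopentenones, should place the double bond away from the methoxy-bearing carbon without creating a stereocentre.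

Step 5
Reactants: 7
Product: 8 (4R,5R)-2-iodo-5-methoxy-4-(3,4,5-trimethoxyphenyl)cyclopent-2-en-1-one
Conditions: I2, pyridine, CH2Cl2, 0 °C to rt
Reagents that add atoms: iodine, II
Why: α-Iodination of the enone by pyridine conjugate addition, iodination of the resulting enolate and elimination (a Baylis–Hillman-type sequence) is reliable for cyclopentenones and leaves both stereocentres alone.

Step 6
Reactants: 8; 9 tributyl(prop-2-en-1-yl)stannane
Product: 10 (4R,5R)-5-methoxy-2-(prop-2-en-1-yl)-4-(3,4,5-trimethoxyphenyl)cyclopent-2-en-1-one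
Conditions: Pd2(dba)3 (2.5 mol %), AsPh3, CuI, NMP, 40 °C
Reagents that add atoms: none
Why: Stille coupling of the α-iodoenone with the allylstannane under arsine-ligand, copper-assisted conditions should install the allyl group at C2 without forming a stereocentre.

Step 7
Reactants: 10
Product: 11 {[(3S,4R,5R)-5-methoxy-3-methyl-2-(prop-2-en-1-yl)-4-(3,4,5-trimethoxyphenyl)cyclopent-1-en-1-yl]oxy}trimethylsilane
Conditions: MeMgBr, CuBr·SMe2 (10 mol %), Me3SiCl, THF, −78 °C; Et3N, cold aq. NaHCO3 work-up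
Reagents that add atoms: methylmagnesium bromide, C[Mg]Br; chlorotrimethylsilane, C[Si](C)(C)Cl
Why: Copper-catalysed conjugate addition with silyl trapping should deliver methyl anti to the adjacent aryl group (trans, the later C6) and store the allyl-bearing enolate as a single tetrasubstituted silyl enol ether.

Step 8
Reactants: 11; 12 methyl 2-methoxyprop-2-enoate
Product: 16 {[(1S,5R,6S,7R)-1,3-dimethoxy-6-methyl-8-oxo-5-(prop-2-en-1-yl)-7-(3,4,5-trimethoxyphenyl)bicyclo[3.2.1]oct-2-en-2-yl]oxy}trimethylsilane, via lithium enolate 13 (not isolated), via Michael adduct 14 (not isolated), via bicyclic lithium enolate 15 (not isolated)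
Conditions: MeLi (1.0 equiv), THF, 0 °C; 12, −78 to −20 °C; LiN(SiMe3)2 (1.5 equiv), −20 to 0 °C; Me3SiCl, −78 °C to rt
Reagents that add atoms: chlorotrimethylsilane, C[Si](C)(C)Cl
Why: Proposed new method: MeLi cleaves the O–Si bond of 11 and frees the regiodefined tetrasubstituted enolate 13, whose allyl-bearing carbon adds to the CH2 terminus of acrylate 12 (bond C4–C5); the ester enolate 14 then takes the proton from the methoxy-bearing α′-carbon through a six-membered transition state, the α-methoxy ketone enolate so formed attacks the ester carbonyl (bond C1–C2), LiN(SiMe3)2 removes the C3 hydrogen of the diketone so that methoxide cannot reopen it, and Me3SiCl traps enolate 15. The closest known reaction types are the Michael–Claisen (3+3) annulation of ketone enolates with acrylates to cyclohexane-1,3-diones and the α,α′-annulation of cyclopentanone enamines with acryloyl chloride to bicyclo[3.2.1]octane-2,8-diones; a lithium enolate of a fully substituted cyclopentanone with an α-alkoxyacrylate ester has not been used in this way. The six-membered ring C1–C2–C3–C4–C5–C8 closes by 6-(enolendo)-exo-trig acylation. C5 is controlled by the adjacent C6 methyl group, the acrylate adding to the enolate face anti to it, and C1 is controlled by the tether, because the three-carbon chain can reach C1 only on the face it already occupies, which leaves the C1 methoxy group exo and the C7 aryl group endo. The step needs site selectivity between the two α-carbons and 1,4- over 1,2-addition: the first is secured by making 13 from the silyl enol ether with no proton source present until C5 is quaternary, the second by the hindered enolate meeting an unsubstituted acrylate terminus.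

Step 9
Reactants: 16
Product: 17 (1R,5S,6S,7R)-1,3-dimethoxy-6-methyl-5-(prop-2-en-1-yl)-7-(3,4,5-trimethoxyphenyl)bicyclo[3.2.1]oct-3-ene-2,8-dione
Conditions: Pd(OAc)2 (1.1 equiv), MeCN, rt
Reagents that add atoms: none
Why: Saegusa–Ito oxidation should give the 3-methoxy enone because the palladium enolate at C3 has β-hydrogens only on C4, and no stereocentre is formed.

Step 10
Reactants: 17
Product: 18 (1S,2R,5S,6S,7R)-2-hydroxy-1,3-dimethoxy-6-methyl-5-(prop-2-en-1-yl)-7-(3,4,5-trimethoxyphenyl)bicyclo[3.2.1]oct-3-en-8-one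
Conditions: NaBH4, CeCl3·7H2O, MeOH, −78 °C
Reagents that add atoms: none
Why: Luche 1,2-reduction should take the conjugated C2 carbonyl in preference to the C8 ketone held between two quaternary bridgeheads, and hydride should come from the open exo face because the endo face is covered by the C7 aryl group, which gives the 2-endo alcohol (2R).

Step 11
Reactants: 18
Product: 19 (1S,2R,5S,6S,7R)-1,3-dimethoxy-6-methyl-8-oxo-5-(prop-2-en-1-yl)-7-(3,4,5-trimethoxyphenyl)bicyclo[3.2.1]oct-3-en-2-yl acetate (CNP0181407.1)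
Conditions: Ac2O, pyridine, DMAP (cat.), CH2Cl2, rt
Reagents that add atoms: acetic anhydride, CC(=O)OC(C)=O
Why: DMAP-catalysed acetylation of the secondary alcohol proceeds with retention at C2 and should give the target.

**Compound list**

1 | (4R)-4-[(tert-butyldimethylsilyl)oxy]cyclopent-2-en-1-one | O=C1C=C[C@H](O[Si](C)(C)C(C)(C)C)C1 | starting material
2 | (3,4,5-trimethoxyphenyl)magnesium bromide | COc1cc([Mg]Br)cc(OC)c1OC | starting material
3 | {[(3S,4R)-4-[(tert-butyldimethylsilyl)oxy]-3-(3,4,5-trimethoxyphenyl)cyclopent-1-en-1-yl]oxy}trimethylsilane | C[Si](C)(C)OC1=C[C@@H](c2cc(OC)c(OC)c(OC)c2)[C@H](O[Si](C)(C)C(C)(C)C)C1 | intermediate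
4 | (2R,3S,4R)-4-[(tert-butyldimethylsilyl)oxy]-3-(3,4,5-trimethoxyphenyl)-2-[(trimethylsilyl)oxy]cyclopentan-1-one | O=C1[C@H](O[Si](C)(C)C)[C@@H](c2cc(OC)c(OC)c(OC)c2)[C@H](O[Si](C)(C)C(C)(C)C)C1 | intermediate (not isolated)
5 | (2R,3R,4R)-4-[(tert-butyldimethylsilyl)oxy]-2-hydroxy-3-(3,4,5-trimethoxyphenyl)cyclopentan-1-one | O=C1[C@H](O)[C@@H](c2cc(OC)c(OC)c(OC)c2)[C@H](O[Si](C)(C)C(C)(C)C)C1 | intermediate
6 | (2R,3R,4R)-4-[(tert-butyldimethylsilyl)oxy]-2-methoxy-3-(3,4,5-trimethoxyphenyl)cyclopentan-1-one | O=C1[C@H](OC)[C@@H](c2cc(OC)c(OC)c(OC)c2)[C@H](O[Si](C)(C)C(C)(C)C)C1 | intermediate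
7 | (4R,5R)-5-methoxy-4-(3,4,5-trimethoxyphenyl)cyclopent-2-en-1-one | O=C1C=C[C@H](c2cc(OC)c(OC)c(OC)c2)[C@H]1OC | intermediate
8 | (4R,5R)-2-iodo-5-methoxy-4-(3,4,5-trimethoxyphenyl)cyclopent-2-en-1-one | O=C1C(I)=C[C@H](c2cc(OC)c(OC)c(OC)c2)[C@H]1OC | intermediate
9 | tributyl(prop-2-en-1-yl)stannane | C=CC[Sn](CCCC)(CCCC)CCCC | starting material
10 | (4R,5R)-5-methoxy-2-(prop-2-en-1-yl)-4-(3,4,5-trimethoxyphenyl)cyclopent-2-en-1-one | O=C1C(CC=C)=C[C@H](c2cc(OC)c(OC)c(OC)c2)[C@H]1OC | intermediate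
11 | {[(3S,4R,5R)-5-methoxy-3-methyl-2-(prop-2-en-1-yl)-4-(3,4,5-trimethoxyphenyl)cyclopent-1-en-1-yl]oxy}trimethylsilane | C=CCC1=C(O[Si](C)(C)C)[C@H](OC)[C@@H](c2cc(OC)c(OC)c(OC)c2)[C@@H]1C | intermediate
12 | methyl 2-methoxyprop-2-enoate | C=C(OC)C(=O)OC | starting material
13 | lithium (3S,4R,5R)-5-methoxy-3-methyl-2-(prop-2-en-1-yl)-4-(3,4,5-trimethoxyphenyl)cyclopent-1-en-1-olate | C=CCC1=C([O-])[C@H](OC)[C@@H](c2cc(OC)c(OC)c(OC)c2)[C@@H]1C.[Li+] | intermediate (not isolated)
14 | lithium 1,2-dimethoxy-3-[(1R,2S,3R,4R)-4-methoxy-2-methyl-5-oxo-1-(prop-2-en-1-yl)-3-(3,4,5-trimethoxyphenyl)cyclopentyl]prop-1-en-1-olate (ester enolate of the Michael adduct) | C=CC[C@]1(CC(OC)=C([O-])OC)C(=O)[C@H](OC)[C@@H](c2cc(OC)c(OC)c(OC)c2)[C@@H]1C.[Li+] | intermediate (not isolated)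
15 | lithium (1S,5R,6S,7R)-1,3-dimethoxy-6-methyl-8-oxo-5-(prop-2-en-1-yl)-7-(3,4,5-trimethoxyphenyl)bicyclo[3.2.1]oct-2-en-2-olate | C=CC[C@]12CC(OC)=C([O-])[C@](OC)(C1=O)[C@@H](c1cc(OC)c(OC)c(OC)c1)[C@@H]2C.[Li+] | intermediate (not isolated)
16 | {[(1S,5R,6S,7R)-1,3-dimethoxy-6-methyl-8-oxo-5-(prop-2-en-1-yl)-7-(3,4,5-trimethoxyphenyl)bicyclo[3.2.1]oct-2-en-2-yl]oxy}trimethylsilane | C=CC[C@]12CC(OC)=C(O[Si](C)(C)C)[C@](OC)(C1=O)[C@@H](c1cc(OC)c(OC)c(OC)c1)[C@@H]2C | intermediate
17 | (1R,5S,6S,7R)-1,3-dimethoxy-6-methyl-5-(prop-2-en-1-yl)-7-(3,4,5-trimethoxyphenyl)bicyclo[3.2.1]oct-3-ene-2,8-dione | C=CC[C@]12C=C(OC)C(=O)[C@](OC)(C1=O)[C@@H](c1cc(OC)c(OC)c(OC)c1)[C@@H]2C | intermediate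
18 | (1S,2R,5S,6S,7R)-2-hydroxy-1,3-dimethoxy-6-methyl-5-(prop-2-en-1-yl)-7-(3,4,5-trimethoxyphenyl)bicyclo[3.2.1]oct-3-en-8-one | C=CC[C@]12C=C(OC)[C@@H](O)[C@](OC)(C1=O)[C@@H](c1cc(OC)c(OC)c(OC)c1)[C@@H]2C | intermediate
19 | (1S,2R,5S,6S,7R)-1,3-dimethoxy-6-methyl-8-oxo-5-(prop-2-en-1-yl)-7-(3,4,5-trimethoxyphenyl)bicyclo[3.2.1]oct-3-en-2-yl acetate | C=CC[C@]12C=C(OC)[C@@H](OC(C)=O)[C@](OC)(C1=O)[C@@H](c1cc(OC)c(OC)c(OC)c1)[C@@H]2C | target

**Totals and risks**

Total step count: 11. Longest linear sequence: 11 steps (from 1).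

Steps most likely to fail:

Step 8 (proposed new method). The conjugate addition may be too slow on the captodative acrylate, or the bridged β-diketone may reopen by retro-Claisen attack of methoxide before it is deprotonated. The fallback sets out from 11 and comes back at 17 by known chemistry, an Effenberger-type double C-acylation of the silyl enol ether. Dimethyl methoxymalonate would be saponified (LiOH, THF–H2O, then acid) to methoxymalonic acid F1, which oxalyl chloride and catalytic DMF would convert into methoxymalonyl dichloride F2. F2 and 11 (CH2Cl2, −20 °C to rt) should give the enolised trione (1R,5S,6S,7R)-4-hydroxy-1,3-dimethoxy-6-methyl-5-(prop-2-en-1-yl)-7-(3,4,5-trimethoxyphenyl)bicyclo[3.2.1]oct-3-ene-2,8-dione F3, by acylation at the allyl-bearing carbon anti to methyl and a second acylation of the enol at the methoxy-bearing carbon. O-Triflation at C4 (Tf2O, 2,6-lutidine, CH2Cl2, −78 °C; any C2 regioisomer would be removed by chromatography) would give the vinylogous triflate (1R,5S,6S,7R)-1,3-dimethoxy-6-methyl-2,8-dioxo-5-(prop-2-en-1-yl)-7-(3,4,5-trimethoxyphenyl)bicyclo[3.2.1]oct-3-en-4-yl trifluoromethanesulfonate F4. Palladium-catalysed formate reduction (Pd(OAc)2, PPh3, Bu3N, HCO2H, DMF, 60 °C) would then give 17.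

Step 10. Hydride may also attack the bridging C8 ketone (loss of chemoselectivity). The fallback sets out from 17 and comes back at 19. Exhaustive reduction (NaBH4, MeOH, 0 °C to rt) should give the diol (1R,2R,5S,6S,7R,8S)-1,3-dimethoxy-6-methyl-5-(prop-2-en-1-yl)-7-(3,4,5-trimethoxyphenyl)bicyclo[3.2.1]oct-3-ene-2,8-diol F5. The less hindered allylic C2 hydroxyl would be acetylated selectively (Ac2O, 1 equiv, pyridine, 0 °C) to (1R,2R,5S,6S,7R,8S)-8-hydroxy-1,3-dimethoxy-6-methyl-5-(prop-2-en-1-yl)-7-(3,4,5-trimethoxyphenyl)bicyclo[3.2.1]oct-3-en-2-yl acetate F6. The C8 alcohol, flanked by two quaternary carbons, would then be oxidised back with Dess–Martin periodinane to give 19.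

Step 4. DBU may remove the benzylic γ-hydrogen of the product, leading to double-bond migration into conjugation with the aryl group and loss of the aryl-bearing stereocentre. The fallback sets out from 6 and comes back at 7. The silyl ether would first be cleaved (HF·pyridine, THF, 0 °C) to (2R,3S,4R)-4-hydroxy-2-methoxy-3-(3,4,5-trimethoxyphenyl)cyclopentan-1-one F7. Mesylation (MsCl, Et3N, CH2Cl2, −20 °C) would give (1R,2R,3R)-3-methoxy-4-oxo-2-(3,4,5-trimethoxyphenyl)cyclopentyl methanesulfonate F8, which should eliminate under the weak amine base to 7.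

Further compounds
F1 | step 8 | methoxymalonic acid (2-methoxypropanedioic acid) | COC(C(=O)O)C(=O)O
F2 | step 8 | methoxymalonyl dichloride (2-methoxypropanedioyl dichloride) | COC(C(=O)Cl)C(=O)Cl
F3 | step 8 | (1R,5S,6S,7R)-4-hydroxy-1,3-dimethoxy-6-methyl-5-(prop-2-en-1-yl)-7-(3,4,5-trimethoxyphenyl)bicyclo[3.2.1]oct-3-ene-2,8-dione | C=CC[C@]12C(O)=C(OC)C(=O)[C@](OC)(C1=O)[C@@H](c1cc(OC)c(OC)c(OC)c1)[C@@H]2C
F4 | step 8 | (1R,5S,6S,7R)-1,3-dimethoxy-6-methyl-2,8-dioxo-5-(prop-2-en-1-yl)-7-(3,4,5-trimethoxyphenyl)bicyclo[3.2.1]oct-3-en-4-yl trifluoromethanesulfonate | C=CC[C@]12C(OS(=O)(=O)C(F)(F)F)=C(OC)C(=O)[C@](OC)(C1=O)[C@@H](c1cc(OC)c(OC)c(OC)c1)[C@@H]2C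
F5 | step 10 | (1R,2R,5S,6S,7R,8S)-1,3-dimethoxy-6-methyl-5-(prop-2-en-1-yl)-7-(3,4,5-trimethoxyphenyl)bicyclo[3.2.1]oct-3-ene-2,8-diol | C=CC[C@]12C=C(OC)[C@@H](O)[C@](OC)([C@H]1O)[C@@H](c1cc(OC)c(OC)c(OC)c1)[C@@H]2C
F6 | step 10 | (1R,2R,5S,6S,7R,8S)-8-hydroxy-1,3-dimethoxy-6-methyl-5-(prop-2-en-1-yl)-7-(3,4,5-trimethoxyphenyl)bicyclo[3.2.1]oct-3-en-2-yl acetate | C=CC[C@]12C=C(OC)[C@@H](OC(C)=O)[C@](OC)([C@H]1O)[C@@H](c1cc(OC)c(OC)c(OC)c1)[C@@H]2C
F7 | step 4 | (2R,3S,4R)-4-hydroxy-2-methoxy-3-(3,4,5-trimethoxyphenyl)cyclopentan-1-one | O=C1[C@H](OC)[C@@H](c2cc(OC)c(OC)c(OC)c2)[C@H](O)C1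
F8 | step 4 | (1R,2R,3R)-3-methoxy-4-oxo-2-(3,4,5-trimethoxyphenyl)cyclopentyl methanesulfonate | O=C1[C@H](OC)[C@@H](c2cc(OC)c(OC)c(OC)c2)[C@H](OS(C)(=O)=O)C1
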